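**Numbering used throughout.** 1 4-bromo-2,6-dimethoxyphenol; 2 its benzyl ether; 3 the aryllithium from 2; 4 the ring A methyl ketone; 5 its trifluoroacetyl derivative; 6 the ring A diazoketone; 7 methanol; 8 3-(benzyloxy)-4-methoxybenzaldehyde; 9 the enol formed from 6 and 7; 10 the open-chain hydroxy ketone; 11 the protected chromanone; 12 the target.

## Analysis of the target

Compound 12 is a 2-aryl-2,3-dihydro-4H-chromen-4-one (a flavanone). Ring A (C4a to C8a) carries hydroxyls at C5 and C6 and a methoxy group at C7; ring C (O1, C2, C3, C4) carries the ketone at C4 and a methoxy group at C3; ring B at C2 is a 3-hydroxy-4-methoxyphenyl group. The two stereocentres are adjacent, C2 (R) and C3 (R), with the aryl and methoxy groups trans and both equatorial on the half-chair of ring C. They are not equally robust. C3 is alpha to the ketone, epimerises through the enol and settles in the trans arrangement, so only C2 needs absolute control. C2 is a benzylic ether carbon para to a methoxy donor and beta to the ketone; it is lost if ring C opens, by elimination of the O1 phenoxide from the C3 enolate under strong base or by ionisation of C2–O1 under strong acid. The sensitive groups are the ring A catechol (oxidation, metal chelation), the beta-alkoxy ketone, and three methyl ethers (O3, O7, O4') that must survive while O5, O6 and O3' end as free hydroxyls. The difficulty lies in six oxygen substituents in three different states, a ring A substituted at five of six positions, and an O3 methyl group that cannot be installed late without base strong enough to open ring C. The strategy rests on C3: its four attachments are hydrogen, methoxy, the C4 acyl carbon and the bond to the carbinol carbon C2, which is the pattern left when a ketocarbene carbon takes up methanol and is intercepted by an aldehyde.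

## Retrosynthetic reasoning

**12 from 11.** The last disconnection removes protecting groups only: the O–CH2Ph bonds at O6 and O3' and the O–CH3 bond at O5. O5 is carried as a methyl ether on purpose. With methyl on O5 and O7 and benzyl on O6, the ring A building block is symmetric, so the carbon that becomes C4a has no competitor. In 11 the O5 methyl differs from the O7 methyl by lying peri to the C4 carbonyl, which lets a chelating boron halide single it out. The forward step has to free three hydroxyls without touching the O3, O7 and O4' methyl ethers or the C2–O1 bond.

**11 from 10.** Ring C is opened at O1–C8a, so that C8a carries bromine and C2 a free hydroxyl. Cutting O1–C2 instead would decide the configuration of the benzylic carbon in the ring closure, by substitution or conjugate addition at a centre that ionises easily. Cutting O1–C8a means the C2–O bond made in the open chain is never broken again. Cutting C4–C4a would require acylation of ring A with the stereocentres of the chain exposed to Lewis acid. The gain is an acyclic hydroxy ketone 10 whose two stereocentres are the two carbons of an aldol unit. The forward reaction is a copper-mediated aryl ether formation from a secondary alcohol and an aryl bromide activated by the ortho ketone; its base also equilibrates C3.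

**10 from 6, 7 and 8.** Both bonds at C3 that simple precursors lack are cut together: C3–OMe and C2–C3 (chromanone numbering). This splits 10 into three components, each carrying one piece of C3's environment: diazoketone 6 supplies the carbon with its hydrogen and acyl group, methanol 7 the methoxy group, aldehyde 8 the carbinol carbon with ring B. Cutting C2–C3 alone would be an ordinary aldol of a preformed methoxy ketone; it costs an extra step. The forward reaction must make the metal carbenoid from 6 add 7, then let the resulting enol 9 attack 8 before it tautomerises, and it must fix the configuration of the carbinol carbon. The neighbouring centre is corrected later.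

**6 from 4 via 5.** The diazo group is traced back to the methyl group of ketone 4 by diazo transfer. A methyl ketone is not acidic enough for direct transfer, so it is activated in the flask as its trifluoroacetyl derivative 5. This avoids a hindered acid chloride and diazomethane.

**4 from 2 via 3.** The aryl–acyl bond is cut. Electrophilic acylation would reach the same carbon, but the Lewis acids needed at a position wedged between bromine and methoxy strip aryl benzyl ethers and demethylate the ether next to the new ketone. The bond is therefore made from the other polarity. The only two ring hydrogens of 2 are equivalent and each lies between bromine and a methoxy group, the most acidic site on the ring; a lithium amide removes one without halogen–metal exchange to give 3, which is acylated by an amide-type acetyl donor that stops at the ketone.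

**2 from 1.** The benzyl ether is cut back to commercial phenol 1. Aldehyde 8 is purchased.

## Alternatives that were turned down

**Alternative 1:** Same O1–C8a bond, but C8a is an unfunctionalised C–H. The precursor is the open-chain catechol A1. Anodic oxidation turns its ring A catechol into an o-quinone whose C4a=C8a bond is conjugated to the C5 carbonyl and carries the C4 acyl group. The C2 hydroxyl adds at C8a (6-endo-trig oxa-Michael) and tautomerisation returns the catechol A2.
- For: no halogen on ring A, no metal and no base at the ring closure, so the aldol unit is not exposed to retro-aldol conditions. O5 and O6 are already free, so only one hydrogenolysis remains. On protecting-group economy after the ring closure this plan is stronger than the chosen one.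
- Against: A2 is again a catechol, richer in electrons than A1 by one more ether oxygen, so it oxidises more easily than the substrate and over-oxidation is built in. A hindered secondary alcohol must beat water and electrolyte for the quinone in a geometrically slow endo closure.
- The plan also does not say how A1 is obtained as one enantiomer. The same C2–C3 bond still has to be made asymmetrically, with the catechol protected during that step and freed before the electrolysis.
- Comparison: the chosen route makes that bond and the C3–OMe bond in its key step and closes the ring with a known reaction type. Alternative 1 would add a second unproven step to a route that already needs one.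

**Alternative 2:** Ring C is cut at C3=C4 after adjusting the oxidation state. The diene A3 (an aryl 1-arylallyl ether with an ortho vinyl group) is closed by second-generation Grubbs catalyst to the 2H-chromene A4.
- For: ring-closing metathesis of such dienes is dependable, neutral and free of base. C2 would come from an enantioenriched allylic ether made by known asymmetric allylic substitution. On the reliability of the ring-closing event itself this plan is stronger than the copper closure of step 5.
- Against: the ring closure delivers neither the C4 ketone nor the C3 methoxy group. From A4 the alkene must be dioxygenated anti to the aryl group, the C3 and C4 hydroxyls told apart, O3 methylated and C4 oxidised, at least three further steps.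
- 2-Aryl-2H-chromenes with donor-rich rings are configurationally fragile: thermal electrocyclic opening to an o-quinone methide or acid ionisation to a benzopyrylium ion erases C2.
- Ring A of A3 needs a fourth oxygen at C8a and a vinyl group at C4a, a longer building-block synthesis than the two steps from 1 to 4.
- Comparison: the chosen route installs C3–OMe and the C4 oxidation state directly and keeps C2 as a saturated carbinol throughout.

**Alternative 3:** O1–C8a and C4–C4a are cut together. CsF releases the ring A aryne from silyl triflate A5; the alkoxide of hydroxy ester A6 adds at C8a, the aryne carbon remote from the C5 methoxy group, and the aryl anion at C4a attacks the ester to close ring C, giving A7, which is the same structure as 11.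
- For: it is the most convergent plan, with two bonds and the ring in one step. The stereocentres of A6 come from auxiliary-controlled glycolate aldol chemistry with predictable outcome; on stereochemical reliability it is stronger than the chosen key step. The inductive effect of the C5 methoxy group directs the addition the right way.
- Against: after the alkoxide adds, the aryl anion must attack an ester in preference to taking a proton from the next hydroxyl in solution, and for aliphatic alcohols simple aryl ether formation is the usual result. Fluoride and alkoxide also invite retro-aldol cleavage and C3 epimerisation of A6.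
- A5 is a pentasubstituted benzene with silyl and triflate placed on adjacent carbons, several steps beyond 2. The auxiliary must be attached and removed. The end game from A7 is identical, so nothing is saved later.
- Comparison: the chosen route is shorter (six steps), builds the chain from three cheap components, and places its uncertainty in a step fed by inexpensive material, not at a ring closure fed by auxiliary-derived material.

Key step: step 4

Assumption: aldehyde 8 is taken as a purchased compound (it is one benzylation away from isovanillin).
Assumption: the sense of induction of the chiral phosphoric acid in step 4 cannot be derived with certainty; it is to be established on the first run.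

## Route

Step 1
Reactants: 1 4-bromo-2,6-dimethoxyphenol
Product: 2 2-(benzyloxy)-5-bromo-1,3-dimethoxybenzene
Conditions: BnBr, K2CO3, DMF, rt
Reagents that add atoms: benzyl bromide, BrCc1ccccc1
Why: Williamson ether synthesis: the phenoxide of 1 displaces bromide from benzyl bromide (SN2); the aryl bromide is inert under these conditions.

Step 2
Reactants: 2 2-(benzyloxy)-5-bromo-1,3-dimethoxybenzene
Product: 4 1-[3-(benzyloxy)-6-bromo-2,4-dimethoxyphenyl]ethan-1-one, via aryllithium 3 (not isolated)
Conditions: LiN(i-Pr)2, THF, −78 °C; MeC(O)N(OMe)Me, −78 → −40 °C; aq. NH4Cl
Reagents that add atoms: N-methoxy-N-methylacetamide, CC(=O)N(C)OC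
Why: Directed ortho-metalation: the two ring hydrogens of 2 are equivalent and each lies between bromine and a methoxy group, and a lithium amide deprotonates there without bromine–lithium exchange. Aryllithium 3 is kept at −78 °C to suppress loss of LiBr and is acylated by the Weinreb amide, whose chelated tetrahedral adduct releases ketone 4 only on work-up.

Step 3
Reactants: 4 1-[3-(benzyloxy)-6-bromo-2,4-dimethoxyphenyl]ethan-1-one
Product: 6 1-[3-(benzyloxy)-6-bromo-2,4-dimethoxyphenyl]-2-diazoethan-1-one, via trifluoroacetyl diketone 5 (not isolated)
Conditions: LiN(SiMe3)2, THF, −78 °C; CF3CO2CH2CF3; aq. HCl; then 4-AcNHC6H4SO2N3, Et3N, H2O (1 equiv), MeCN, rt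
Reagents that add atoms: 4-acetamidobenzenesulfonyl azide, CC(=O)Nc1ccc(cc1)S(=O)(=O)N=[N+]=[N-]
Why: Detrifluoroacetylative diazo transfer (Danheiser): the kinetic enolate of methyl ketone 4 is trifluoroacetylated to diketone 5, whose enolate adds to the sulfonyl azide and fragments with transfer of the trifluoroacetyl group to nitrogen, leaving the diazo group on the former methyl carbon. Direct transfer to the unactivated ketone would not proceed.

Step 4
Reactants: 6 1-[3-(benzyloxy)-6-bromo-2,4-dimethoxyphenyl]-2-diazoethan-1-one; 7 methanol; 8 3-(benzyloxy)-4-methoxybenzaldehyde
Product: 10 (2R,3R)-1-[3-(benzyloxy)-6-bromo-2,4-dimethoxyphenyl]-3-[3-(benzyloxy)-4-methoxyphenyl]-3-hydroxy-2-methoxypropan-1-one, via enol 9 (not isolated)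
Conditions: Rh2(OAc)4 (2 mol %), TRIP [3,3'-bis(2,4,6-triisopropylphenyl)-1,1'-binaphthyl-2,2'-diyl hydrogen phosphate] (10 mol %, used as whichever enantiomer delivers the (R) carbinol), 4 Å MS, CH2Cl2, −20 °C; 6 added over 2 h to 7 (1.2 equiv) and 8 (1.5 equiv)
Reagents that add atoms: none
Why: Proposed new method: Rh2(OAc)4 converts diazoketone 6 into an electrophilic rhodium carbenoid with loss of N2, the oxygen of methanol 7 adds to it, and the protic oxonium ylide relaxes to enol 9, which the phosphoric acid holds through its P=O oxygen while its P–OH activates the carbonyl of aldehyde 8, so that C–C bond formation overtakes the 1,2-proton shift that would end in plain O–H insertion. The closest known reaction type is the Rh2(OAc)4 and chiral Brønsted acid co-catalysed three-component coupling of aryldiazoacetates with alcohols and aldehydes or imines through trapped oxonium ylides; an acceptor-only aryl diazomethyl ketone combined with an electron-rich benzaldehyde has not been shown. No ring is closed: the step forms the C3–OMe and C2–C3 bonds of the later ring C (C2–OMe and C2–C3 of 10) in an open chain. The carbinol centre C3 of 10 is set by the phosphoric acid, which shields one face of the bound aldehyde inside its 3,3'-aryl pocket. The methoxy-bearing centre C2 of 10 follows from the enol geometry in the same hydrogen-bonded assembly; the anti isomer drawn as 10 cyclises directly to the trans ring, but the syn isomer is equally usable because this centre is equilibrated in step 5. The selectivity required is chemoselectivity for three-component coupling over two-component O–H insertion, over carbonyl-ylide formation between the carbenoid and 8, and over capture of the carbenoid by the ortho methoxy oxygen. It is served by slow addition of 6 to an excess of 8 with only a slight excess of 7, by sieves and low temperature, and in the substrate by methanol being a far better nucleophile than the flanked aryl ether oxygen and by the enol carbon of 9 carrying only hydrogen and methoxy.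

Step 5
Reactants: 10 (2R,3R)-1-[3-(benzyloxy)-6-bromo-2,4-dimethoxyphenyl]-3-[3-(benzyloxy)-4-methoxyphenyl]-3-hydroxy-2-methoxypropan-1-one
Product: 11 (2R,3R)-6-(benzyloxy)-2-[3-(benzyloxy)-4-methoxyphenyl]-3,5,7-trimethoxy-2,3-dihydro-4H-chromen-4-one
Conditions: CuI (10 mol %), 3,4,7,8-tetramethyl-1,10-phenanthroline (20 mol %), Cs2CO3 (1.5 equiv), toluene, 80 °C
Reagents that add atoms: none
Why: Ullmann-type intramolecular C–O coupling: the C–Br bond ortho to the ketone is activated toward the phenanthroline-ligated copper alkoxide, and the secondary alkoxide closes ring C through O1–C8a as a six-membered ring without touching the C2–O bond, so C2 stays (R). The carbonate equilibrates the enolisable C3 toward the trans, diequatorial arrangement, so any C2 epimer of 10 carried from step 4 converges on 11.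

Step 6
Reactants: 11 (2R,3R)-6-(benzyloxy)-2-[3-(benzyloxy)-4-methoxyphenyl]-3,5,7-trimethoxy-2,3-dihydro-4H-chromen-4-one
Product: 12 (2R,3R)-5,6-dihydroxy-2-(3-hydroxy-4-methoxyphenyl)-3,7-dimethoxy-2,3-dihydro-4H-chromen-4-one
Conditions: BCl3 (6 equiv), C6HMe5 (6 equiv), CH2Cl2, −78 → 0 °C; MeOH/H2O
Reagents that add atoms: none
Why: Lewis-acid ether cleavage: BCl3 cleaves the two aryl benzyl ethers at low temperature, pentamethylbenzene trapping the benzyl cation before it can alkylate rings A and B. On warming to 0 °C the boron chelated between the C4 carbonyl and O5 lets chloride remove only the peri methyl group; the O7, O4' and O3 methyl ethers lack this six-membered chelate and should persist, and neither stereocentre is touched.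

## Compound list

1 | 4-bromo-2,6-dimethoxyphenol | COc1cc(Br)cc(OC)c1O | starting material
2 | 2-(benzyloxy)-5-bromo-1,3-dimethoxybenzene | COc1cc(Br)cc(OC)c1OCc1ccccc1 | intermediate
3 | [3-(benzyloxy)-6-bromo-2,4-dimethoxyphenyl]lithium | [Li]c1c(Br)cc(OC)c(OCc2ccccc2)c1OC | intermediate
4 | 1-[3-(benzyloxy)-6-bromo-2,4-dimethoxyphenyl]ethan-1-one | COc1cc(Br)c(C(C)=O)c(OC)c1OCc1ccccc1 | intermediate
5 | 1-[3-(benzyloxy)-6-bromo-2,4-dimethoxyphenyl]-4,4,4-trifluorobutane-1,3-dione | COc1cc(Br)c(C(=O)CC(=O)C(F)(F)F)c(OC)c1OCc1ccccc1 | intermediate
6 | 1-[3-(benzyloxy)-6-bromo-2,4-dimethoxyphenyl]-2-diazoethan-1-one | COc1cc(Br)c(C(=O)C=[N+]=[N-])c(OC)c1OCc1ccccc1 | intermediate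
7 | methanol | CO | starting material
8 | 3-(benzyloxy)-4-methoxybenzaldehyde | COc1ccc(C=O)cc1OCc1ccccc1 | starting material
9 | 1-[3-(benzyloxy)-6-bromo-2,4-dimethoxyphenyl]-2-methoxyethen-1-ol (enol form of the protic oxonium ylide) | COC=C(O)c1c(Br)cc(OC)c(OCc2ccccc2)c1OC | intermediate
10 | (2R,3R)-1-[3-(benzyloxy)-6-bromo-2,4-dimethoxyphenyl]-3-[3-(benzyloxy)-4-methoxyphenyl]-3-hydroxy-2-methoxypropan-1-one | COc1ccc([C@@H](O)[C@@H](OC)C(=O)c2c(Br)cc(OC)c(OCc3ccccc3)c2OC)cc1OCc1ccccc1 | intermediate
11 | (2R,3R)-6-(benzyloxy)-2-[3-(benzyloxy)-4-methoxyphenyl]-3,5,7-trimethoxy-2,3-dihydro-4H-chromen-4-one | COc1ccc([C@H]2Oc3cc(OC)c(OCc4ccccc4)c(OC)c3C(=O)[C@@H]2OC)cc1OCc1ccccc1 | intermediate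
12 | (2R,3R)-5,6-dihydroxy-2-(3-hydroxy-4-methoxyphenyl)-3,7-dimethoxy-2,3-dihydro-4H-chromen-4-one | COc1ccc([C@H]2Oc3cc(OC)c(O)c(O)c3C(=O)[C@@H]2OC)cc1O | target

## Step count and risk

Total step count: 6. Longest linear sequence: 6 steps (1 → 2 → 4 → 6 → 10 → 11 → 12); 7 and 8 enter in step 4.

**Step 4 (key step, proposed new method).**
- Most likely failure: the enol tautomerises to the plain O–H insertion product before the weakly electrophilic, electron-rich aldehyde can intercept it.
- Also possible: weak binding of the aldehyde to the phosphoric acid giving poor facial selectivity at the carbinol carbon, and capture of the carbenoid by the ortho methoxy oxygen.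

**Step 5.**
- Most likely failure: retro-aldol cleavage of the caesium alkoxide of 10 at 80 °C, which either loses material or, through re-addition, erodes the configuration of the carbinol carbon. Base-induced dehydration of the beta-hydroxy ketone is a second possibility.
- Fallback, from 10 back to 11:
  - NaBH4 (THF/MeOH, 0 °C) gives (2R,3R)-1-[3-(benzyloxy)-6-bromo-2,4-dimethoxyphenyl]-3-[3-(benzyloxy)-4-methoxyphenyl]-2-methoxypropane-1,3-diol F1 as a mixture of C1 epimers, which cannot undergo retro-aldol cleavage.
  - The same CuI/phenanthroline coupling closes the ring through the C3 hydroxyl, the only one that can reach C–Br in a six-membered ring, giving (2R,3S)-6-(benzyloxy)-2-[3-(benzyloxy)-4-methoxyphenyl]-3,5,7-trimethoxy-3,4-dihydro-2H-chromen-4-ol F2 as a mixture of C4 epimers.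
  - Dess–Martin periodinane returns the ketone 11.

**Step 6.**
- Most likely failure: over-demethylation, at O3 through a five-membered boron chelate with the ketone, or at O7 and O4' assisted by the neighbouring aryloxyboron groups.
- Also possible: Lewis-acid ionisation of the C2–O1 bond with epimerisation at C2.
- Fallback, from 11 back to 12:
  - Hydrogenolysis (H2, Pd/C, EtOAc, rt) removes both benzyl groups under neutral conditions to give (2R,3R)-6-hydroxy-2-(3-hydroxy-4-methoxyphenyl)-3,5,7-trimethoxy-2,3-dihydro-4H-chromen-4-one F3.
  - MgI2·OEt2 (toluene/Et2O, 50 °C) then removes only the chelated O5 methyl group, giving 12.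

**Step 2.**
- Most likely failure: loss of LiBr from aryllithium 3 to an aryne on any warming, or proton transfer from the acetyl donor to the hindered aryllithium, which returns 2.
- Fallback, from 2 back to 4:
  - Magnesiation with TMPMgCl·LiCl (THF, 0 °C to rt) gives [3-(benzyloxy)-6-bromo-2,4-dimethoxyphenyl]magnesium chloride F4, which does not eliminate.
  - Addition to acetaldehyde gives racemic 1-[3-(benzyloxy)-6-bromo-2,4-dimethoxyphenyl]ethan-1-ol F5.
  - Dess–Martin periodinane oxidises it to 4.

## Further compounds

F1 | step 5 | (2R,3R)-1-[3-(benzyloxy)-6-bromo-2,4-dimethoxyphenyl]-3-[3-(benzyloxy)-4-methoxyphenyl]-2-methoxypropane-1,3-diol (C1 epimers) | COc1ccc([C@@H](O)[C@@H](OC)C(O)c2c(Br)cc(OC)c(OCc3ccccc3)c2OC)cc1OCc1ccccc1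
F2 | step 5 | (2R,3S)-6-(benzyloxy)-2-[3-(benzyloxy)-4-methoxyphenyl]-3,5,7-trimethoxy-3,4-dihydro-2H-chromen-4-ol (C4 epimers) | COc1ccc([C@H]2Oc3cc(OC)c(OCc4ccccc4)c(OC)c3C(O)[C@@H]2OC)cc1OCc1ccccc1
F3 | step 6 | (2R,3R)-6-hydroxy-2-(3-hydroxy-4-methoxyphenyl)-3,5,7-trimethoxy-2,3-dihydro-4H-chromen-4-one | COc1ccc([C@H]2Oc3cc(OC)c(O)c(OC)c3C(=O)[C@@H]2OC)cc1O
F4 | step 2 | [3-(benzyloxy)-6-bromo-2,4-dimethoxyphenyl]magnesium chloride | Cl[Mg]c1c(Br)cc(OC)c(OCc2ccccc2)c1OC
F5 | step 2 | 1-[3-(benzyloxy)-6-bromo-2,4-dimethoxyphenyl]ethan-1-ol (racemic) | COc1cc(Br)c(C(C)O)c(OC)c1OCc1ccccc1
A1 | alternative 1 | (2R,3R)-3-[3-(benzyloxy)-4-methoxyphenyl]-1-(2,3-dihydroxy-4-methoxyphenyl)-3-hydroxy-2-methoxypropan-1-one | COc1ccc([C@@H](O)[C@@H](OC)C(=O)c2ccc(OC)c(O)c2O)cc1OCc1ccccc1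
A2 | alternative 1 | (2R,3R)-2-[3-(benzyloxy)-4-methoxyphenyl]-5,6-dihydroxy-3,7-dimethoxy-2,3-dihydro-4H-chromen-4-one | COc1ccc([C@H]2Oc3cc(OC)c(O)c(O)c3C(=O)[C@@H]2OC)cc1OCc1ccccc1
A3 | alternative 2 | (S)-1-[3-(benzyloxy)-4-methoxyphenyl]prop-2-en-1-yl 4-(benzyloxy)-2-ethenyl-3,5-dimethoxyphenyl ether | COc1ccc([C@H](C=C)Oc2cc(OC)c(OCc3ccccc3)c(OC)c2C=C)cc1OCc1ccccc1
A4 | alternative 2 | (2S)-6-(benzyloxy)-2-[3-(benzyloxy)-4-methoxyphenyl]-5,7-dimethoxy-2H-chromene | COc1ccc([C@H]2Oc3cc(OC)c(OCc4ccccc4)c(OC)c3C=C2)cc1OCc1ccccc1
A5 | alternative 3 | 4-(benzyloxy)-3,5-dimethoxy-2-(trimethylsilyl)phenyl trifluoromethanesulfonate | COc1cc(OS(=O)(=O)C(F)(F)F)c([Si](C)(C)C)c(OC)c1OCc1ccccc1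
A6 | alternative 3 | methyl (2R,3R)-3-[3-(benzyloxy)-4-methoxyphenyl]-3-hydroxy-2-methoxypropanoate | COc1ccc([C@@H](O)[C@@H](OC)C(=O)OC)cc1OCc1ccccc1
A7 | alternative 3 | (2R,3R)-6-(benzyloxy)-2-[3-(benzyloxy)-4-methoxyphenyl]-3,5,7-trimethoxy-2,3-dihydro-4H-chromen-4-one | COc1ccc([C@H]2Oc3cc(OC)c(OCc4ccccc4)c(OC)c3C(=O)[C@@H]2OC)cc1OCc1ccccc1
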